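Two questions stood over one flask: how much target it held at the end, and how far its dissolved gas stood from saturation. The dusk run is this same flask in its first minutes; the winter run is an earlier flask with half the starting material.

| setting | dusk | winter | flask |
|---|---|---|---|
| starting material | 0.10 M | 0.050 M | 0.10 M |
| gas phase | 6.1 mM (held) | 6.1 mM (held) | 6.1 mM (held) |
| catalyst | 0.15 mM | 0.15 mM | 0.15 mM |
| remark | the very flask that is asked about, followed so far | run made earlier |  |
| time |  |  | 10 h |

- dusk (time / min: target / %): 6.00: 0.4; 10.0: 1.7; 15.0: 1.5; 25.0: 2.0; 40.0: 4.0; 80.0: 8.7
- winter (time / h: target / %): 1.50: 18.7; 3.00: 36.1; 5.00: 55.1; 6.00: 60.5; 8.00: 71.6; 10.0: 72.3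

(scatter of a reading: 1 percentage point)

* amount of target at 10 h, in percent of the starting material charged
* concentration of dissolved gas in solution at 10 h, in percent of saturation

- at the start none of the gas is dissolved
- steps thought possible: gas phase <-> dissolved gas; starting material + dissolved gas + catalyst <-> catalyst + target; dissolved gas + catalyst + target -> catalyst + over-reaction product

I took the uptake of starting material as the target formed by the last dusk reading and by the winter reading at 3.00 h:

dusk rate = 6.52 mM h⁻¹
winter rate = 6.02 mM h⁻¹

The two rates stood close although the dusk charge was twice the winter one, so I took gas transfer as the rate-limiting step. I carried one quantity, the clearing time 15.3 h, the charge of starting material divided by the uptake rate. I reckoned the winter flask's clearing time in the same way at 8.31 h.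

I held the rate steady and booked the starting material, the limiting reagent, in percent of the charge:

gone by 10 h = 10 h / 15.3 h = 65.2%
still starting material = 34.8%
target = 57.4%
over-reaction product = 7.80%

The target line is the winter reading, interpolated at the same share of its clearing time, and I assumed that share carries over. No reading shows dissolved gas, so my ledger has no line for it.

The forecast gave 56% target and 43% of saturation, on the ground of a reaction “largely limited by gas transfer”.

The flask gave 60.6% target and 22.6% of saturation, with 35% of the starting material left against my 34.8%.

    gas phase ⇌ dissolved gas, rate k1*(csat - [dissolved gas]) (kL = 3.80 × 10⁻⁴ s⁻¹)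
    starting material + dissolved gas + catalyst ⇌ catalyst + target (K = 4800 M⁻¹, k = 270 M⁻² s⁻¹)
    dissolved gas + catalyst + target → catalyst + over-reaction product (k = 27.0 M⁻² s⁻¹)

For the neighbouring flask, with 0.025 M of starting material, I reckoned at the dusk rate a clearing time of 3.83 h, so 10 h counted 2.61 clearing times, and the reckoned uptake exceeded its charge. That flask kept 3.75% of its starting material and held 65.0% target, and its over-reaction product stood at 31.3%.

The numbers in the tables were computed for substances that don't exist; the scatter is artificial.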